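The oak run is this very flask followed to 900 min, and I read it for the share of the flask's contents that ends up as G.

- oak: Q 29 mM; the very flask that is asked about, followed so far
- flask: Q 29 mM; time 25 h

oak run (percent of the Q charged)

| time / min | G / % | Q / % |
|---|---|---|
| 150 | 15.2 | 28.7 |
| 300 | 19.7 | 21.2 |
| 480 | 22.8 | 15.9 |
| 600 | 25.6 | 13.1 |
| 720 | 26.3 | 12.0 |
| 900 | 27.6 | 10.1 |

(standard deviation of a reading: 0.3 percentage points)

1. G, in percent of the Q first charged, at 25 h
2. which option adds most G ("none" when 2 percentage points or less is all one gets) (north / north-east / south / none)
3. G present, with what was taken out counted in, in percent of the Q first charged, after north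
4. G present, with what was taken out counted in, in percent of the Q first charged, after north-east

- north: at 25 h add Q, 50.0% of the amount charged, then wait 8.0 h
- north-east: at 25 h take out 90% of the G then present, then wait 8.0 h
- south: change nothing and wait 8.0 h more

- G taken out counts as made
- the numbers in the tables scatter with a standard deviation of 0.3 percentage points
- additions bring no volume worth counting

With the main step from Q to G by itself, G in the oak run would be the charge minus Q, 89.9% at 900 min, but the reading is 27.6%. Adding a one-way side loss in fixed proportion, I take the 21.3% of spent Q found as G at 150 min, which would hold G to 21.3% of the charge, yet the last reading is more than that. So I added the rest: a hidden pool and steps running both ways. Q plus G stood at 38.7% at 600 min and 37.7% at 900 min, with Q still at 10.1%.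

For reversible first-order steps, the rate integrates late to an exponential tail, so equal time steps shrink G's rise by a constant factor. From 300 min to 600 min to 900 min that factor reads 0.339, a half-life of 192 min. Summing the series gives the keeping share f, the fraction of whatever the flask contains that stands as G once relaxed: 28.6%, a reading of thermodynamic control.

My reckoning for the flask at 25 h was 28.5%. Assuming f does not depend on the amount, and taking 8.0 h (2.50 half-lives) as enough, north gives f of the enlarged contents, 42.9%. North-east banks 25.8% and keeps f of the remainder, 47.0%. So I chose north-east, which I reckoned to give more than north.

The forecast said 30.5% at 25 h, north as best, 50.5% after north and 32% after north-east, holding that “nothing shows G reverses”.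

The flask held 28.9%, and north-east was best at 47.2%, against 40.8% after north and a gain of 0.25 percentage points from south.

    Q ⇌ X (K = 1.10, k = 2.60 × 10⁻⁴ s⁻¹)
    G ⇌ L (K = 1.90, k = 4.10 × 10⁻⁴ s⁻¹)
    Q ⇌ G (K = 4.00, k = 9.30 × 10⁻⁵ s⁻¹)

North-east landed 0.20 points from my reckoning and north 2.1 points below it. The neighbour flask, with the same charge read at 6.0 h, takes the same tail from the 300 min reading: f less the remaining gap gives 21.4%, and that neighbour flask held 21.2% of G.

(The numbers in the tables are simulated with constants of no real substance, and the scatter is random.)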